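Numbering (prostanoid): C1 ester carbon; C5=C6 and C7=C8 the diene; ring A = C8–C12 (C9 ketone, C10 chlorine, C12 carbinol); C13–C20 the octenyl chain.
Retrosynthetic cuts, in order: the O–Si bond at C12; the diene σ-bond C6–C7; the exocyclic C7=C8 bond; C10–Cl; C12–C13. Ring A itself is bought.
Enabling feature: in the 5-methylene form of ring A, C8 lies between the C9 carbonyl carbon and the fully substituted C12, so palladium bound at C8 finds β-hydrogens only on C7. A C7–H bond of the bare C7H2=C8 group can therefore be the coupling handle, and one dehydrogenative (oxidative Heck) vinylation brings in C1–C6, the C6–C7 bond and both diene geometries.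
Forward order: octenyl chain onto C12 of the bought ring, carbonyl moved to C9, chlorine onto C10 by way of the 10,11-epoxide, C7 added as a methylene group, C1–C6 joined, silyl group removed.
Stereochemistry: C12 comes from addition anti to the bought C9 silyloxy stereocentre, which is then oxidised away. 14Z comes from (Z)-oct-2-en-1-ol through a configurationally stable allylbarium, 5E from syn hydroboration, and 7E from the β-hydride elimination.

Key step: step 10

Remark: the carbinol centre of the given SMILES is read as S (O > C8 > C11 > C13); with attack anti to the silyloxy group this calls for the S enantiomer of the commercial 4-silyloxycyclopentenone.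

Step 1
Reactants: 1 (Z)-oct-2-en-1-ol
Product: 2 (Z)-1-chlorooct-2-ene
Conditions: PPh3, CCl4, CH2Cl2, 0 to 23 °C
Reagents that add atoms: carbon tetrachloride, ClC(Cl)(Cl)Cl
Why: Appel reaction, in which chloride displaces the alkoxyphosphonium group at the primary carbon in an SN2 manner, so that neither allylic transposition nor loss of the Z geometry is expected.

Step 2
Reactants: 2 (Z)-1-chlorooct-2-ene; 3 (S)-4-[(tert-butyldimethylsilyl)oxy]cyclopent-2-en-1-one
Product: 6 (1R,4S)-4-[(tert-butyldimethylsilyl)oxy]-1-[(2Z)-oct-2-en-1-yl]cyclopent-2-en-1-ol, via (Z)-oct-2-enylbarium chloride 4 (not isolated), via chlorobarium alkoxide 5 (not isolated)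
Conditions: BaI2, lithium biphenylide (2 equiv), THF, 23 °C; 2, −78 °C; 3, −78 °C; H2O
Reagents that add atoms: none
Why: Allylbarium carbonyl addition: allylbarium reagents made from Rieke barium at −78 °C hold their Z geometry and attack ketones 1,2 through the unsubstituted α-carbon, and attack on C1 of 3 from the face anti to the C4 silyloxy group should set the future C12 centre with its hydroxyl cis to the silyl ether, any minor epimer being removable by chromatography.

Step 3
Reactants: 6 (1R,4S)-4-[(tert-butyldimethylsilyl)oxy]-1-[(2Z)-oct-2-en-1-yl]cyclopent-2-en-1-ol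
Product: 7 (1R,4S)-1-[(2Z)-oct-2-en-1-yl]cyclopent-2-ene-1,4-diol
Conditions: Bu4NF, THF, 0 to 23 °C
Reagents that add atoms: none
Why: Fluoride-induced silyl ether cleavage, chosen because its non-acidic medium spares the ionisable tertiary allylic alcohol and both stereocentres.

Step 4
Reactants: 7 (1R,4S)-1-[(2Z)-oct-2-en-1-yl]cyclopent-2-ene-1,4-diol
Product: 8 (4R)-4-hydroxy-4-[(2Z)-oct-2-en-1-yl]cyclopent-2-en-1-one
Conditions: MnO2, CH2Cl2, 23 °C
Reagents that add atoms: none
Why: Selective allylic alcohol oxidation with MnO2: only the C9 carbinol carries a hydrogen, so the relay stereocentre is erased, the carbonyl group arrives at C9, and C12 is left as the only stereocentre under neutral conditions that cannot start a retro-aldol opening.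

Step 5
Reactants: 8 (4R)-4-hydroxy-4-[(2Z)-oct-2-en-1-yl]cyclopent-2-en-1-one
Product: 9 (4R)-4-[(2Z)-oct-2-en-1-yl]-4-[(triethylsilyl)oxy]cyclopent-2-en-1-one
Conditions: Et3SiOTf, 2,6-lutidine, CH2Cl2, −78 to 0 °C
Reagents that add atoms: triethylsilyl trifluoromethanesulfonate, CC[Si](CC)(CC)OS(=O)(=O)C(F)(F)F
Why: Silyl triflate silylation of a hindered tertiary alcohol with a non-nucleophilic base, which blocks racemisation by retro-aldol cleavage of C8–C12 in the basic steps to come and masks the hydroxyl for the enolate chemistry.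

Step 6
Reactants: 9 (4R)-4-[(2Z)-oct-2-en-1-yl]-4-[(triethylsilyl)oxy]cyclopent-2-en-1-one
Product: 10 (1S,4R,5R)-4-[(2Z)-oct-2-en-1-yl]-4-[(triethylsilyl)oxy]-6-oxabicyclo[3.1.0]hexan-2-one (oxirane anti to the silyloxy group)
Conditions: 30% aq H2O2, NaOH (0.2 equiv), MeOH, 0 °C
Reagents that add atoms: hydrogen peroxide, OO
Why: Weitz–Scheffer nucleophilic epoxidation, in which hydroperoxide anion adds only to the electron-poor C10=C11 bond and leaves the isolated Z alkene alone; attack at C11 anti to the silyloxy group should set the two oxirane centres, both of which vanish again in step 7.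

Step 7
Reactants: 10 (1S,4R,5R)-4-[(2Z)-oct-2-en-1-yl]-4-[(triethylsilyl)oxy]-6-oxabicyclo[3.1.0]hexan-2-one
Product: 12 (4R)-2-chloro-4-[(2Z)-oct-2-en-1-yl]-4-[(triethylsilyl)oxy]cyclopent-2-en-1-one, via trans-chlorohydrin 11 (not isolated)
Conditions: pyridinium chloride, 4 Å molecular sieves, CHCl3, 23 to 50 °C
Reagents that add atoms: pyridinium chloride, [Cl-].c1cc[nH+]cc1
Why: Classical conversion of an α,β-epoxy ketone into an α-chloro enone: chloride opens the protonated oxirane in an SN2 manner at C10, next to the carbonyl group and away from the neopentyl C11, and the α-chloro-β-hydroxy ketone loses water through its most acidic C10 hydrogen, while the weak acid in an aprotic solvent should spare the tertiary silyl ether.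

Step 8
Reactants: 12 (4R)-2-chloro-4-[(2Z)-oct-2-en-1-yl]-4-[(triethylsilyl)oxy]cyclopent-2-en-1-one
Product: 16 (4S)-2-chloro-5-methylidene-4-[(2Z)-oct-2-en-1-yl]-4-[(triethylsilyl)oxy]cyclopent-2-en-1-one, via lithium enolate 13 (not isolated), via Mannich base 14 (not isolated), via trimethylammonium iodide 15 (not isolated)
Conditions: LiN(iPr)2, THF, −78 °C; CH2=NMe2+ I−, −78 to 0 °C; MeI, Et2O, 23 °C; aq NaHCO3, CH2Cl2, 23 °C
Reagents that add atoms: N,N-dimethylmethyleneiminium iodide (Eschenmoser's salt), C=[N+](C)C.[I-]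
Why: Eschenmoser methylenation: C8 is the only enolisable position and loss of silyloxide from the enolate is held back because it would give a cyclopentadienone, so a Mannich reaction at C8 followed by E1cB (Hofmann-type) loss of the quaternised amine gives the exocyclic methylene group, the C8 stereocentre being transient.

Step 9
Reactants: 17 methyl hex-5-ynoate
Product: 18 methyl (5E)-6-(4,4,5,5-tetramethyl-1,3,2-dioxaborolan-2-yl)hex-5-enoate
Conditions: pinacolborane, Cp2ZrHCl (5 mol %), Et3N (5 mol %), neat, 60 °C
Reagents that add atoms: pinacolborane, [H]B1OC(C)(C)C(C)(C)O1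
Why: Zirconocene hydride-catalysed syn hydroboration of a terminal alkyne, which puts boron on the terminal carbon and thereby fixes the 5E geometry without touching the ester.

Step 10
Reactants: 16 (4S)-2-chloro-5-methylidene-4-[(2Z)-oct-2-en-1-yl]-4-[(triethylsilyl)oxy]cyclopent-2-en-1-one; 18 methyl (5E)-6-(4,4,5,5-tetramethyl-1,3,2-dioxaborolan-2-yl)hex-5-enoate
Product: 19 methyl (5E,7E)-7-{(2S)-4-chloro-2-[(2Z)-oct-2-en-1-yl]-5-oxo-2-[(triethylsilyl)oxy]cyclopent-3-en-1-ylidene}hept-5-enoate
Conditions: Pd(OAc)2 (10 mol %), 2,9-dimethyl-1,10-phenanthroline (12 mol %), O2 (1 atm), DMA, 23 °C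
Reagents that add atoms: none
Why: Oxidative (boron) Heck vinylation: 18 transmetalates to the phenanthroline-bound divalent palladium acetate with retention of its E geometry, the alkenylpalladium adds syn across C7H2=C8 with carbon going to the open, electrophilic C7 and palladium to C8, syn β-hydride elimination follows, and O2 returns the palladium hydride (zerovalent palladium) to the divalent state. The closest known reaction type is the O2-driven, base-free coupling of alkenylboronates with acrylates, methacrylates and vinyl ketones to give dienoates and dienones, and its last stage is that of a Saegusa–Ito oxidation, since the C8 palladium species is a palladium enolate. No ring is closed and no stereocentre is made; C12 is a spectator. Because C8 is flanked by the C9 carbonyl carbon and the hydrogen-free C12, only a C7 hydrogen can be lost, so the exocyclic position of the new double bond is fixed by the substrate, and the rotamer that keeps the incoming chain away from the C9 oxygen and leads to the planar, more stable dienone should give the 7E geometry, as in Heck reactions of α-methylene lactones and ketones. Site selectivity is needed among three C=C bonds and one C–Cl bond: C10=C11 is trisubstituted, chlorinated and neopentyl at C11, C14=C15 is internal and unactivated, and the vinylic chloride should stay intact because zerovalent palladium on a nitrogen ligand under O2 is reoxidised faster than it can insert. The neutral medium at 23 °C leaves the silyl ether, the methyl ester and the base-sensitive dienone alone.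

Step 11
Reactants: 19 methyl (5E,7E)-7-{(2S)-4-chloro-2-[(2Z)-oct-2-en-1-yl]-5-oxo-2-[(triethylsilyl)oxy]cyclopent-3-en-1-ylidene}hept-5-enoate
Product: 20 methyl (5E,7E)-7-{(2S)-4-chloro-2-hydroxy-2-[(2Z)-oct-2-en-1-yl]-5-oxocyclopent-3-en-1-ylidene}hept-5-enoate
Conditions: HF·pyridine, pyridine, THF, 0 °C
Reagents that add atoms: none
Why: Fluoride-assisted cleavage of the triethylsilyl ether under buffered, weakly acidic conditions, which neither ionise the carbinol (its cation would be destabilised by the dienone) nor enolise or isomerise the dienone, so that C12 and the three alkene geometries are kept.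

Compound list
1 | (Z)-oct-2-en-1-ol | CCCCC/C=C\CO | starting material
2 | (Z)-1-chlorooct-2-ene | CCCCC/C=C\CCl | intermediate
3 | (S)-4-[(tert-butyldimethylsilyl)oxy]cyclopent-2-en-1-one | O=C1C=C[C@@H](O[Si](C)(C)C(C)(C)C)C1 | starting material
4 | (Z)-oct-2-enylbarium chloride | CCCCC/C=C\C[Ba]Cl | intermediate
5 | chlorobarium alkoxide of 6 | CCCCC/C=C\C[C@]1(O[Ba]Cl)C=C[C@@H](O[Si](C)(C)C(C)(C)C)C1 | intermediate
6 | (1R,4S)-4-[(tert-butyldimethylsilyl)oxy]-1-[(2Z)-oct-2-en-1-yl]cyclopent-2-en-1-ol | CCCCC/C=C\C[C@]1(O)C=C[C@@H](O[Si](C)(C)C(C)(C)C)C1 | intermediate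
7 | (1R,4S)-1-[(2Z)-oct-2-en-1-yl]cyclopent-2-ene-1,4-diol | CCCCC/C=C\C[C@]1(O)C=C[C@@H](O)C1 | intermediate
8 | (4R)-4-hydroxy-4-[(2Z)-oct-2-en-1-yl]cyclopent-2-en-1-one | CCCCC/C=C\C[C@]1(O)C=CC(=O)C1 | intermediate
9 | (4R)-4-[(2Z)-oct-2-en-1-yl]-4-[(triethylsilyl)oxy]cyclopent-2-en-1-one | CCCCC/C=C\C[C@]1(O[Si](CC)(CC)CC)C=CC(=O)C1 | intermediate
10 | (1S,4R,5R)-4-[(2Z)-oct-2-en-1-yl]-4-[(triethylsilyl)oxy]-6-oxabicyclo[3.1.0]hexan-2-one | CCCCC/C=C\C[C@]1(O[Si](CC)(CC)CC)[C@@H]2O[C@@H]2C(=O)C1 | intermediate
11 | (2R,3S,4R)-2-chloro-3-hydroxy-4-[(2Z)-oct-2-en-1-yl]-4-[(triethylsilyl)oxy]cyclopentan-1-one | CCCCC/C=C\C[C@]1(O[Si](CC)(CC)CC)[C@H](O)[C@@H](Cl)C(=O)C1 | intermediate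
12 | (4R)-2-chloro-4-[(2Z)-oct-2-en-1-yl]-4-[(triethylsilyl)oxy]cyclopent-2-en-1-one | CCCCC/C=C\C[C@]1(O[Si](CC)(CC)CC)C=C(Cl)C(=O)C1 | intermediate
13 | lithium C8=C9 enolate of 12 | CCCCC/C=C\C[C@]1(O[Si](CC)(CC)CC)C=C(Cl)C(O[Li])=C1 | intermediate
14 | (4R,5R)-2-chloro-5-[(dimethylamino)methyl]-4-[(2Z)-oct-2-en-1-yl]-4-[(triethylsilyl)oxy]cyclopent-2-en-1-one (aminomethyl drawn trans to silyloxy; both C5 epimers converge) | CCCCC/C=C\C[C@]1(O[Si](CC)(CC)CC)C=C(Cl)C(=O)[C@@H]1CN(C)C | intermediate
15 | N-methyl (trimethylammonium) iodide of 14 | CCCCC/C=C\C[C@]1(O[Si](CC)(CC)CC)C=C(Cl)C(=O)[C@@H]1C[N+](C)(C)C.[I-] | intermediate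
16 | (4S)-2-chloro-5-methylidene-4-[(2Z)-oct-2-en-1-yl]-4-[(triethylsilyl)oxy]cyclopent-2-en-1-one | CCCCC/C=C\C[C@]1(O[Si](CC)(CC)CC)C=C(Cl)C(=O)C1=C | intermediate
17 | methyl hex-5-ynoate | C#CCCCC(=O)OC | starting material
18 | methyl (5E)-6-(4,4,5,5-tetramethyl-1,3,2-dioxaborolan-2-yl)hex-5-enoate | COC(=O)CCC/C=C/B1OC(C)(C)C(C)(C)O1 | intermediate
19 | methyl (5E,7E)-7-{(2S)-4-chloro-2-[(2Z)-oct-2-en-1-yl]-5-oxo-2-[(triethylsilyl)oxy]cyclopent-3-en-1-ylidene}hept-5-enoate | CCCCC/C=C\C[C@]1(O[Si](CC)(CC)CC)C=C(Cl)C(=O)/C1=C/C=C/CCCC(=O)OC | intermediate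
20 | methyl (5E,7E)-7-{(2S)-4-chloro-2-hydroxy-2-[(2Z)-oct-2-en-1-yl]-5-oxocyclopent-3-en-1-ylidene}hept-5-enoate | CCCCC/C=C\C[C@]1(O)C=C(Cl)C(=O)/C1=C/C=C/CCCC(=O)OC | target

Total step count: 11. Longest linear sequence: 10 steps (steps 1 to 8, 10 and 11).

Steps most likely to fail

1. Step 10. The C8 palladium enolate may be protonated before β-hydride elimination, which gives net conjugate addition. The bulk at C12 may erode the 7E selectivity, the boronate may homocouple, or the methylene dienone may oligomerise. The fallback sets out from 12 and comes back at 19, so 16 and 18 are not needed; it joins the chain at C7–C8 by an aldol–elimination sequence instead. Cross metathesis of methyl hex-5-enoate with crotonaldehyde (second-generation Hoveyda–Grubbs catalyst, CH2Cl2, 40 °C) should give methyl (E)-7-oxohept-5-enoate F1. The lithium enolate 13 made from 12 (LiN(iPr)2, THF, −78 °C) adds to it to give the C7 aldol adduct F2. Mesylation (MsCl, Et3N, CH2Cl2, 0 °C) gives the allylic mesylate F3, and E1cB elimination (DBU, CH2Cl2, 0 °C) leads to 19.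

2. Step 2. Ketone 3 may enolise and then lose silyloxide by β-elimination, facial selectivity at C1 may be poor, or α-selectivity and Z geometry may be partly lost if the allylbarium warms. The fallback sets out from 3 and comes back at 6; it builds the chain in stages from a symmetrical allyl nucleophile, so that no regiochemical or geometrical question arises at the addition. Allylmagnesium bromide with CeCl3 (THF, −78 °C) adds 1,2 and anti to the silyloxy group to give the allyl carbinol F4. Lemieux–Johnson cleavage of its monosubstituted alkene (OsO4 cat., NaIO4, 2,6-lutidine, dioxane–H2O) gives the β-hydroxy aldehyde F5. A Z-selective Wittig reaction with hexylidenetriphenylphosphorane (hexyltriphenylphosphonium bromide, NaN(SiMe3)2, THF, −78 °C) then gives 6.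

3. Step 7. The triethylsilyl ether may be lost under the acidic chloride source, or the elimination may run in the wrong direction at the chlorohydrin stage (enolisation toward C8 with expulsion of the C12 silyloxy group). The fallback sets out from 10 and comes back at 12; it separates opening from elimination and fixes the direction of elimination with a leaving group. LiCl and AcOH in THF open the oxirane and 11 is isolated. Its only free hydroxyl, at C11, is converted into the chlorohydrin mesylate F6 (MsCl, Et3N, CH2Cl2, −20 °C), which undergoes E1cB elimination through the C10 hydrogen on warming with Et3N to give 12.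

Further compounds
F1 | step 10 | methyl (E)-7-oxohept-5-enoate | COC(=O)CCC/C=C/C=O
F2 | step 10 | C7 aldol adduct of 12 and F1 (one C7 epimer drawn; all diastereomers converge) | CCCCC/C=C\C[C@]1(O[Si](CC)(CC)CC)C=C(Cl)C(=O)[C@@H]1[C@H](O)/C=C/CCCC(=O)OC
F3 | step 10 | allylic mesylate of F2 | CCCCC/C=C\C[C@]1(O[Si](CC)(CC)CC)C=C(Cl)C(=O)[C@@H]1[C@H](OS(C)(=O)=O)/C=C/CCCC(=O)OC
F4 | step 2 | allyl carbinol, (1R,4S)-4-[(tert-butyldimethylsilyl)oxy]-1-(prop-2-en-1-yl)cyclopent-2-en-1-ol | C=CC[C@]1(O)C=C[C@@H](O[Si](C)(C)C(C)(C)C)C1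
F5 | step 2 | β-hydroxy aldehyde (allyl group of F4 cut to CH2CHO, ring stereocentres unchanged) | O=CC[C@]1(O)C=C[C@@H](O[Si](C)(C)C(C)(C)C)C1
F6 | step 7 | chlorohydrin mesylate (C11 methanesulfonate of 11) | CCCCC/C=C\C[C@]1(O[Si](CC)(CC)CC)[C@H](OS(C)(=O)=O)[C@@H](Cl)C(=O)C1
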